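The earlier runs and the new flask are simulated on assumed constants, noise included.

What stands in the autumn flask after 15 d, and what, if anything, has stopped it there? This is the same flask whose early readings are given, so those readings speak for it directly.

| flask | Ej | Kj | remark | time |
|---|---|---|---|---|
| autumn | 0.096 M | 0.048 M | the very flask that is asked about, followed so far |  |
| flask | 0.096 M | 0.0480 M |  | 15 d |

autumn run (percent of the Ej charged)

| time / d | KjEb / % | Eb / % |
|---|---|---|
| 0.208 | 19.6 | 0 |
| 0.500 | 46.2 | 9.4 |
| 1.25 | 46.6 | 38.0 |
| 2.50 | 45.9 | 38.5 |

(standard deviation of a reading: 0.3 percentage points)

- as a solid, counted per litre of solution: Ej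
- at the start none of Ej is in solution
- what has only dissolved of Ej counts as not reacted
- the reaction counts as stopped when no species that holds the Ej changes by six tenths of a point or more over the second half of the time

- at 15 d, what has stopped the reaction, if anything has (for what has run out or reacted, a solid counts together with what of it has only dissolved) (forward and back rates have come level / all of Ej has reacted / it is still moving / Kj has run out first)
- amount of KjEb at 15 d, in percent of the Ej charged
- amount of Eb at 15 d, in percent of the Ej charged
- amount of KjEb if the flask were left three thousand times as long, in percent of the Ej charged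

The bench rule for such a charge takes one Kj for each Ej that ends in KjEb, with Kj as the limiting reagent, and it uses as the zero of the scale the case in which every Kj arrives there. This gives the Kj ceiling, the charge of Kj over the charge of Ej, which is 50.0 % of the Ej charged in the autumn flask. The rule reads KjEb standing flat at this ceiling as the end of the Kj. The three later readings of KjEb in the autumn flask do stand flat, but their mean of 46.2 % is 0.924 of the ceiling, and the gap of 3.8 percentage points, beside a scatter of 0.3 points, is read as real, so the rule stops working at this border. Yet between 0.500 d and 1.25 d the readings of the autumn flask show Eb gaining 29 points while KjEb goes from 46.2 % to 46.6 %, and Eb that piles up there beside a flat KjEb is read here as Eb that meets no free Kj. The reckoning here therefore commits, for the autumn flask, to Kj having run out first, with Kj worth the gap of 3.8 points held in some form the readings do not show, and to KjEb near 46.2 % and Eb near 38.2 % at 15 d, KjEb staying there for the far longer time as well.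

The forecast, parting from this reckoning on the end, names forward and back rates have come level, with 46.2 % of KjEb, 38.3 % of Eb and 46.2 % of KjEb for the far longer time, in its words “This looks like equilibrium”.

The autumn flask gives Kj has run out first, with 46.0 % of KjEb and 38.1 % of Eb at 15 d, and 46.0 % of KjEb for the far longer time.

    Ej ⇌ Ek, rate k1*(cs1 - [Ek]) while solid is left; crystals form when [Ek] > cs1 (solubility = 26.0 mM, k = 0.460 /h)
    Ek + Kj → EkKj (k = 1.30 /M/h)
    Ek ⇌ Eb (K = 3.20, k = 0.360 /h)
    Kj + Eb → KjEb (k = 580 /M/h)

At 0.304 d in the autumn flask, Ek, the dissolved Ej, goes to Eb 19 times as fast as it goes with Kj to EkKj, counting the forward rate of the reversible step alone. At 15.0 d the ceiling of 50.0 % stands in that flask as 46.0 % of KjEb and 4.03 % of EkKj, with 0 % of the Kj left. A second flask charged with 0.16 M of Ej and the same 0.0480 M of Kj has a ceiling of 30.0 %, and at 15.0 d it holds 27.6 % of KjEb and 2.42 % of EkKj, with 0 % of its Kj left.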